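The piperidine is disconnected at N–C2'. C2' is the benzylic carbon on C6 of ring A and sits between the C5 and C7 hydroxyls, so ionisation at C2' gives an ortho-quinone methide. A chiral phosphoric acid turns the racemic carbinol 6 into this methide and guides the tethered carbamate nitrogen onto C2', closing the ring and setting the R centre in one operation. The precursor is a phloroglucinol-derived 1-aryl-5-(methoxycarbonylamino)pentan-1-ol with both ortho hydroxyls free and the para oxygen (the later O1) held as a pivalate. The methyl carbamate later becomes N-methyl; the flavanone C2 is set last by rhodium-catalysed arylation of a chromone.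

Key step: step 5

Assumption: (S)-MeO-F12-BIPHEP in step 10 is written as the working antipode; its sense of induction is not known in advance, and the mirror-image catalyst would be used instead if a first run shows the opposite sense, with no other change. For TRIP in step 5, a first run settles the choice of antipode.

Step 1
Reactants: 1 5-aminopentanoic acid
Product: 2 5-[(methoxycarbonyl)amino]pentanoic acid
Conditions: ClCO2Me, aq. NaOH, 0 °C; then HCl to pH 2
Reagents that add atoms: methyl chloroformate, COC(=O)Cl
Why: Schotten–Baumann acylation of the amine by the chloroformate in aqueous base gives the methyl carbamate, which later serves both as the nitrogen nucleophile and as the source of the N-methyl carbon.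

Step 2
Reactants: 2 5-[(methoxycarbonyl)amino]pentanoic acid; 3 phloroglucinol
Product: 4 methyl N-[5-oxo-5-(2,4,6-trihydroxyphenyl)pentyl]carbamate
Conditions: 3 (2 equiv), BF3·OEt2 (solvent), 80 °C; aq. NaOAc
Reagents that add atoms: none
Why: Friedel–Crafts acylation of the electron-rich phloroglucinol by the BF3-activated acid gives the aryl ketone, the three ring positions being equivalent so that only one monoacyl product can form and the first acyl group deactivating the ring against a second.

Step 3
Reactants: 4 methyl N-[5-oxo-5-(2,4,6-trihydroxyphenyl)pentyl]carbamate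
Product: 5 3,5-dihydroxy-4-{5-[(methoxycarbonyl)amino]pentanoyl}phenyl 2,2-dimethylpropanoate
Conditions: t-BuCOCl (1.05 equiv), Et3N (1.1 equiv), THF, −40 → 0 °C
Reagents that add atoms: pivaloyl chloride, CC(C)(C)C(=O)Cl
Why: Site-selective O-acylation, in which the para hydroxyl is the most acidic one and the only one neither hydrogen-bonded to nor shielded by the ketone, so that one equivalent of base and the bulky acid chloride should esterify it alone, while the electron-poor ester (chosen over an electron-releasing ether) tempers the ring for steps 4 and 5.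

Step 4
Reactants: 5 3,5-dihydroxy-4-{5-[(methoxycarbonyl)amino]pentanoyl}phenyl 2,2-dimethylpropanoate
Product: 6 3,5-dihydroxy-4-{1-hydroxy-5-[(methoxycarbonyl)amino]pentyl}phenyl 2,2-dimethylpropanoate (racemic at the carbinol carbon)
Conditions: NaBH4, THF/EtOH, −20 → 0 °C; pH 7 phosphate buffer; crude product used at once
Reagents that add atoms: none
Why: Borohydride reduction of the aryl ketone, run cold and quenched at neutral pH so that the benzylic alcohol does not ionise to the methide and take up a second hydride; the carbinol is racemic, which does not matter because step 5 passes through a planar intermediate.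

Step 5
Reactants: 6 3,5-dihydroxy-4-{1-hydroxy-5-[(methoxycarbonyl)amino]pentyl}phenyl 2,2-dimethylpropanoate
Product: 8 methyl (2R)-2-{4-[(2,2-dimethylpropanoyl)oxy]-2,6-dihydroxyphenyl}piperidine-1-carboxylate, via ortho-quinone methide 7 (not isolated)
Conditions: TRIP [3,3'-bis(2,4,6-triisopropylphenyl)-1,1'-binaphthyl-2,2'-diyl hydrogen phosphate] (10 mol%) of the handedness that delivers the R piperidine, 4 Å MS, CH2Cl2/toluene, 0 → 25 °C
Reagents that add atoms: none
Why: Proposed new method: the phosphoric acid protonates the benzylic hydroxyl of 6, water leaves with the help of either of the two equivalent ortho hydroxyls, and the resulting ortho-quinone methide 7 stays hydrogen-bonded through its carbonyl oxygen to the phosphate, whose P=O oxygen at the same time holds the carbamate N–H. The nitrogen then adds to the exocyclic methide carbon (aza-conjugate addition), which forms N–C2', closes the piperidine in a 6-exo-trig mode and restores the aromatic ring. The closest known reaction type is the chiral phosphoric acid catalysed enantioselective conjugate addition of external nucleophiles to ortho-quinone methides generated in situ from ortho-hydroxybenzyl alcohols; an intramolecular carbamate closure onto an alkyl-substituted methide of this kind has not been shown. The new stereocentre C2' is set by the catalyst alone, since the bound planar methide is attacked on the face left open by the 2,4,6-triisopropylphenyl groups and the substrate has no other stereocentre. The step needs N-attack over O-attack of the carbamate and ring closure over intermolecular capture or tautomerisation to the vinylphenol; the four-carbon tether (six-membered N-closure against eight-membered O-closure), the symmetric pair of ortho hydroxyls (one methide whichever hydroxyl assists) and the pivalate on the para oxygen, which damps uncatalysed ionisation of 6, re-ionisation of 8 and the nucleophilicity of the ring carbons, should secure this.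

Step 6
Reactants: 8 methyl (2R)-2-{4-[(2,2-dimethylpropanoyl)oxy]-2,6-dihydroxyphenyl}piperidine-1-carboxylate
Product: 9 methyl (2R)-2-{2,6-bis(benzyloxy)-4-[(2,2-dimethylpropanoyl)oxy]phenyl}piperidine-1-carboxylate
Conditions: BnBr (2.5 equiv), K2CO3, n-Bu4NI (cat.), DMF, 25 °C
Reagents that add atoms: benzyl bromide, BrCc1ccccc1
Why: Williamson etherification of both phenoxides with benzyl bromide caps the ortho oxygens, which shuts off any return to a quinone methide and so protects C2' from racemisation in all later steps.

Step 7
Reactants: 9 methyl (2R)-2-{2,6-bis(benzyloxy)-4-[(2,2-dimethylpropanoyl)oxy]phenyl}piperidine-1-carboxylate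
Product: 10 3,5-bis(benzyloxy)-4-[(2R)-1-methylpiperidin-2-yl]phenol
Conditions: LiAlH4 (excess), THF, 0 → 60 °C; H2O/aq. NaOH work-up
Reagents that add atoms: none
Why: Lithium aluminium hydride reduces the methyl carbamate to the N-methyl amine (the carbamate carbon becomes the methyl group) and in the same operation cleaves the pivalate reductively to the free para phenol, neither process touching C2'.

Step 8
Reactants: 10 3,5-bis(benzyloxy)-4-[(2R)-1-methylpiperidin-2-yl]phenol
Product: 11 1-{2,4-bis(benzyloxy)-6-hydroxy-3-[(2R)-1-methylpiperidin-2-yl]phenyl}ethan-1-one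
Conditions: Ac2O, BF3·OEt2 (4 equiv), CH2Cl2, 0 → 25 °C; aq. NaOAc
Reagents that add atoms: acetic anhydride, CC(=O)OC(C)=O
Why: Friedel–Crafts C-acetylation ortho to the free phenol, where the para position is blocked by the piperidine, the two open ring positions are equivalent and the amine is tied up by the Lewis acid, so that the ortho-hydroxy ketone formed fixes which oxygen becomes O1.

Step 9
Reactants: 11 1-{2,4-bis(benzyloxy)-6-hydroxy-3-[(2R)-1-methylpiperidin-2-yl]phenyl}ethan-1-one
Product: 13 5,7-bis(benzyloxy)-6-[(2R)-1-methylpiperidin-2-yl]-4H-chromen-4-one, via enaminone 12 (not isolated)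
Conditions: Me2NCH(OMe)2, toluene, 100 °C; then AcOH, 60 °C
Reagents that add atoms: N,N-dimethylformamide dimethyl acetal, COC(OC)N(C)C
Why: Condensation of the methyl ketone with the amide acetal gives the enaminone, and in acetic acid the ortho hydroxyl adds to the enaminone carbon with loss of dimethylamine (addition–elimination), the standard enaminone route to 3-unsubstituted chromones, in which only the hydroxyl para to the piperidine can close so that the piperidine ends at C6.

Step 10
Reactants: 13 5,7-bis(benzyloxy)-6-[(2R)-1-methylpiperidin-2-yl]-4H-chromen-4-one; 14 [4-(benzyloxy)phenyl]boronic acid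
Product: 15 (2S)-5,7-bis(benzyloxy)-2-[4-(benzyloxy)phenyl]-6-[(2R)-1-methylpiperidin-2-yl]-2,3-dihydro-4H-chromen-4-one
Conditions: 14 (2.5 equiv), [Rh(OH)(L)]2 (3 mol%; L = (S)-MeO-F12-BIPHEP, (S)-2,2'-bis[bis(3,4,5-trifluorophenyl)phosphino]-6,6'-dimethoxy-1,1'-biphenyl), toluene/H2O, 25 °C
Reagents that add atoms: none
Why: Rhodium-catalysed asymmetric 1,4-addition of the arylboronic acid to the chromone (Hayashi–Miyaura reaction), in which the aryl–rhodium species carrying the chiral bisphosphine adds across C2=C3 from one face and the rhodium enolate is protonated by water, so that the new C2 centre (S) is set by the ligand and not by the distant C2' centre, while base-free conditions at room temperature keep the flavanone from ring-opening.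

Step 11
Reactants: 15 (2S)-5,7-bis(benzyloxy)-2-[4-(benzyloxy)phenyl]-6-[(2R)-1-methylpiperidin-2-yl]-2,3-dihydro-4H-chromen-4-one
Product: 16 (2S)-5,7-dihydroxy-2-(4-hydroxyphenyl)-6-[(2R)-1-methylpiperidin-2-yl]-2,3-dihydro-4H-chromen-4-one
Conditions: H2 (1 atm), Pd/C (10 wt%), EtOAc/MeOH, 25 °C, stopped as soon as debenzylation is complete
Reagents that add atoms: none
Why: Hydrogenolysis of the three benzyl ethers over palladium on carbon at one atmosphere releases the three phenols under neutral conditions that should leave the ketone, the C2–O1 bond, the C2'–N bond and both stereocentres alone.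

Compound list
1 | 5-aminopentanoic acid | NCCCCC(=O)O | starting material
2 | 5-[(methoxycarbonyl)amino]pentanoic acid | COC(=O)NCCCCC(=O)O | intermediate
3 | phloroglucinol (benzene-1,3,5-triol) | Oc1cc(O)cc(O)c1 | starting material
4 | methyl N-[5-oxo-5-(2,4,6-trihydroxyphenyl)pentyl]carbamate | COC(=O)NCCCCC(=O)c1c(O)cc(O)cc1O | intermediate
5 | 3,5-dihydroxy-4-{5-[(methoxycarbonyl)amino]pentanoyl}phenyl 2,2-dimethylpropanoate | COC(=O)NCCCCC(=O)c1c(O)cc(OC(=O)C(C)(C)C)cc1O | intermediate
6 | 3,5-dihydroxy-4-{1-hydroxy-5-[(methoxycarbonyl)amino]pentyl}phenyl 2,2-dimethylpropanoate (racemic) | COC(=O)NCCCCC(O)c1c(O)cc(OC(=O)C(C)(C)C)cc1O | intermediate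
7 | 5-hydroxy-4-{5-[(methoxycarbonyl)amino]pentylidene}-3-oxocyclohexa-1,5-dien-1-yl 2,2-dimethylpropanoate (ortho-quinone methide, not isolated) | COC(=O)NCCCCC=C1C(=O)C=C(OC(=O)C(C)(C)C)C=C1O | intermediate
8 | methyl (2R)-2-{4-[(2,2-dimethylpropanoyl)oxy]-2,6-dihydroxyphenyl}piperidine-1-carboxylate | COC(=O)N1CCCC[C@@H]1c1c(O)cc(OC(=O)C(C)(C)C)cc1O | intermediate
9 | methyl (2R)-2-{2,6-bis(benzyloxy)-4-[(2,2-dimethylpropanoyl)oxy]phenyl}piperidine-1-carboxylate | COC(=O)N1CCCC[C@@H]1c1c(OCc2ccccc2)cc(OC(=O)C(C)(C)C)cc1OCc1ccccc1 | intermediate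
10 | 3,5-bis(benzyloxy)-4-[(2R)-1-methylpiperidin-2-yl]phenol | CN1CCCC[C@@H]1c1c(OCc2ccccc2)cc(O)cc1OCc1ccccc1 | intermediate
11 | 1-{2,4-bis(benzyloxy)-6-hydroxy-3-[(2R)-1-methylpiperidin-2-yl]phenyl}ethan-1-one | CN1CCCC[C@@H]1c1c(OCc2ccccc2)cc(O)c(C(C)=O)c1OCc1ccccc1 | intermediate
12 | (2E)-1-{2,4-bis(benzyloxy)-6-hydroxy-3-[(2R)-1-methylpiperidin-2-yl]phenyl}-3-(dimethylamino)prop-2-en-1-one (enaminone, not isolated) | CN1CCCC[C@@H]1c1c(OCc2ccccc2)cc(O)c(C(=O)/C=C/N(C)C)c1OCc1ccccc1 | intermediate
13 | 5,7-bis(benzyloxy)-6-[(2R)-1-methylpiperidin-2-yl]-4H-chromen-4-one | CN1CCCC[C@@H]1c1c(OCc2ccccc2)cc2occc(=O)c2c1OCc1ccccc1 | intermediate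
14 | [4-(benzyloxy)phenyl]boronic acid | OB(O)c1ccc(OCc2ccccc2)cc1 | starting material
15 | (2S)-5,7-bis(benzyloxy)-2-[4-(benzyloxy)phenyl]-6-[(2R)-1-methylpiperidin-2-yl]-2,3-dihydro-4H-chromen-4-one | CN1CCCC[C@@H]1c1c(OCc2ccccc2)cc2c(c1OCc1ccccc1)C(=O)C[C@@H](c1ccc(OCc3ccccc3)cc1)O2 | intermediate
16 | (2S)-5,7-dihydroxy-2-(4-hydroxyphenyl)-6-[(2R)-1-methylpiperidin-2-yl]-2,3-dihydro-4H-chromen-4-one | CN1CCCC[C@@H]1c1c(O)cc2c(c1O)C(=O)C[C@@H](c1ccc(O)cc1)O2 | target

Total step count: 11. Longest linear sequence: 11 steps (1 to 16).

Steps most likely to fail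

Step 5. The carbinol may ionise without the catalyst or react through a loosely bound ion pair, so that ring closure proceeds with poor enantiofacial selectivity. The methide may also tautomerise to the vinylphenol or be captured by a second aromatic ring, and the product may re-ionise with erosion of its enantiomeric purity. The fallback gives up asymmetric catalysis and uses known chemistry, setting out from 6. Acid-catalysed dehydrative N-alkylation of the carbamate by the benzylic alcohol (TsOH·H2O, catalytic, CH2Cl2, 25 °C) should give the racemic piperidine carbamate, methyl 2-{4-[(2,2-dimethylpropanoyl)oxy]-2,6-dihydroxyphenyl}piperidine-1-carboxylate F1. Benzylation under the conditions of step 6 would give the racemic bis(benzyl ether) F2, and LiAlH4 under the conditions of step 7 the racemic amine 3,5-bis(benzyloxy)-4-(1-methylpiperidin-2-yl)phenol F3. Classical resolution follows: the salt of the R amine with di-p-toluoyltartaric acid, the di-p-toluoyltartrate salt F4, is crystallised from ethanol (the acid is taken as the enantiomer with which the salt of the R amine proves the less soluble one). Aqueous NaHCO3 then liberates the free base, and the route is rejoined at 10.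

Step 4. The benzylic oxygen may be lost during the reduction (ionisation to the methide and uptake of a second hydride gives the deoxygenated alkyl chain), or the product may ionise and oligomerise on work-up. The fallback sets out from 5 and blocks the methide pathway during the reduction. Allyl bromide and K2CO3 in DMF should give the bis(allyl ether) ketone, 3,5-bis(allyloxy)-4-{5-[(methoxycarbonyl)amino]pentanoyl}phenyl 2,2-dimethylpropanoate F5. NaBH4 in THF/EtOH would then reduce it to the carbinol, 3,5-bis(allyloxy)-4-{1-hydroxy-5-[(methoxycarbonyl)amino]pentyl}phenyl 2,2-dimethylpropanoate F6, which has no free ortho hydroxyl and cannot form a methide. Allyl transfer to morpholine with Pd(PPh3)4 (zerovalent palladium, catalytic) in THF at 25 °C removes both allyl groups under neutral conditions, and the route is rejoined at 6.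

Step 10. Carbometalation of the electron-rich chromone with its peri alkoxy group may be slow, the tertiary amine may bind the catalyst, and the flavanone may ring-open by retro-oxa-Michael reaction with loss of purity at C2. The fallback sets out from 11 and bypasses 12 and 13. Claisen–Schmidt condensation with 4-(benzyloxy)benzaldehyde (KOH, EtOH, 25 °C) should give the chalcone, (2E)-1-{2,4-bis(benzyloxy)-6-hydroxy-3-[(2R)-1-methylpiperidin-2-yl]phenyl}-3-[4-(benzyloxy)phenyl]prop-2-en-1-one F7. Oxa-Michael ring closure (NaOAc, EtOH, reflux) would then give 15 together with its C2 epimer, the (2R)-flavanone F8. Because C2' is fixed, the two are diastereomers; they would be separated by chromatography or crystallisation, and F8 returned to the equilibration. The route is rejoined at 15.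

Further compounds
F1 | step 5 | methyl 2-{4-[(2,2-dimethylpropanoyl)oxy]-2,6-dihydroxyphenyl}piperidine-1-carboxylate (racemic) | COC(=O)N1CCCCC1c1c(O)cc(OC(=O)C(C)(C)C)cc1O
F2 | step 5 | methyl 2-{2,6-bis(benzyloxy)-4-[(2,2-dimethylpropanoyl)oxy]phenyl}piperidine-1-carboxylate (racemic) | COC(=O)N1CCCCC1c1c(OCc2ccccc2)cc(OC(=O)C(C)(C)C)cc1OCc1ccccc1
F3 | step 5 | 3,5-bis(benzyloxy)-4-(1-methylpiperidin-2-yl)phenol (racemic) | CN1CCCCC1c1c(OCc2ccccc2)cc(O)cc1OCc1ccccc1
F4 | step 5 | 3,5-bis(benzyloxy)-4-[(2R)-1-methylpiperidin-2-yl]phenol 2,3-bis[(4-methylbenzoyl)oxy]butanedioate (1:1 salt, tartrate stereochemistry not shown) | CN1CCCC[C@@H]1c1c(OCc2ccccc2)cc(O)cc1OCc1ccccc1.OC(=O)C(OC(=O)c1ccc(C)cc1)C(OC(=O)c1ccc(C)cc1)C(O)=O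
F5 | step 4 | 3,5-bis(allyloxy)-4-{5-[(methoxycarbonyl)amino]pentanoyl}phenyl 2,2-dimethylpropanoate | COC(=O)NCCCCC(=O)c1c(OCC=C)cc(OC(=O)C(C)(C)C)cc1OCC=C
F6 | step 4 | 3,5-bis(allyloxy)-4-{1-hydroxy-5-[(methoxycarbonyl)amino]pentyl}phenyl 2,2-dimethylpropanoate (racemic) | COC(=O)NCCCCC(O)c1c(OCC=C)cc(OC(=O)C(C)(C)C)cc1OCC=C
F7 | step 10 | (2E)-1-{2,4-bis(benzyloxy)-6-hydroxy-3-[(2R)-1-methylpiperidin-2-yl]phenyl}-3-[4-(benzyloxy)phenyl]prop-2-en-1-one | CN1CCCC[C@@H]1c1c(OCc2ccccc2)cc(O)c(C(=O)/C=C/c2ccc(OCc3ccccc3)cc2)c1OCc1ccccc1
F8 | step 10 | (2R)-5,7-bis(benzyloxy)-2-[4-(benzyloxy)phenyl]-6-[(2R)-1-methylpiperidin-2-yl]-2,3-dihydro-4H-chromen-4-one | CN1CCCC[C@@H]1c1c(OCc2ccccc2)cc2c(c1OCc1ccccc1)C(=O)C[C@H](c1ccc(OCc3ccccc3)cc1)O2
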